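**Assumptions.** (i) Commercial citral (E/Z mixture, achiral) converges to one enantiomer under ammonium-phosphate (ACDC) transfer hydrogenation, because the iminium ions interconvert. (ii) The (R)-TRIP salt gives the 3R-aldehyde from citral; the catalyst enantiomer is chosen to give 3R, checked by [α]D of 3. (iii) Phytyl numbering (C1'–C16') is used below. Natural phylloquinone is (7'R,11'R,2'E), and the target SMILES was checked to encode exactly that.

## Retrosynthesis
- The naphthoquinone ring is purchased as menadiol, so no ring is formed. Phylloquinone comes from Friedel–Crafts C3-allylation of menadiol with isophytol (via the E-allyl cation), then oxidation.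
- Isophytol comes from vinylMgBr plus (6R,10R)-hexahydrofarnesylacetone (9). Compound 9 comes from Wittig homologation of aldehyde 6 with an acetonyl ylide, then global hydrogenation.
- The C7' stereocentre is set by 1,4-transfer hydrogenation (proposed new step) of the 2,4-dienal 5, which comes from Wittig olefination of (R)-citronellal with the commercial "formylcrotyl" C5 phosphonium salt.
- The C11' stereocentre is set first, by organocatalytic transfer hydrogenation of citral to (R)-citronellal.

## Route

**Step 1**
Reactants: 1 citral ((2E/Z)-3,7-dimethylocta-2,6-dienal); 2 Hantzsch ester (diethyl 2,6-dimethyl-1,4-dihydropyridine-3,5-dicarboxylate)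
Product: 3 (R)-citronellal, (3R)-3,7-dimethyloct-6-enal
Conditions: 2 (1.2 equiv), 5 mol % secondary-ammonium (R)-TRIP phosphate salt, MTBE, 50 °C, 24 h
Reagents that add atoms: none (only H is delivered)
Why: Organocatalytic asymmetric counteranion-directed transfer hydrogenation of a β,β-disubstituted enal (List type); the chiral phosphate ion-paired to the iminium delivers hydride to one face and sets C3 (= phytyl C11', R), leaving the isolated prenyl alkene untouched.

**Step 2**
Reactants: 3; 4 (E)-(3-formylbut-2-en-1-yl)triphenylphosphonium chloride
Product: 5 (2E,4E,7R)-3,7,11-trimethyldodeca-2,4,10-trienal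
Conditions: 4 (1.1 equiv), sat. aq. K2CO3/CH2Cl2, rt, 12 h
Reagents that add atoms: 4 (supplies the C5 unit –CH=CH–C(CH3)=CH–CHO; SMILES O=C/C=C(\C)C[P+](c1ccccc1)(c1ccccc1)c1ccccc1.[Cl-])
Why: Wittig olefination with a vinylogously stabilised ylide gives the E-disubstituted alkene and keeps the reagent's E-trisubstituted enal geometry; the C11' stereocentre is β to the aldehyde and cannot epimerise.

**Step 3**
Reactants: 5; 2
Product: 6 (3S,4E,7R)-3,7,11-trimethyldodeca-4,10-dienal (the 3S label reflects CIP priorities with the vinyl group present; it is the spatial arrangement that becomes 7'R)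
Conditions: 2 (1.2 equiv), 5 mol % secondary-ammonium (R)-TRIP salt (same enantiomer as Step 1), MTBE, 40 °C, 36 h
Reagents that add atoms: none
Why: Proposed new method: the secondary ammonium phosphate condenses with 5 to give an (E)-2,4-dienyl iminium/TRIP ion pair. Hydride from 2 is delivered at the β-carbon (C3 of the dienal, = C7'), with the chain trans and the methyl cis to the iminium as in citral, so the same face is attacked. The resulting dienamine is protonated and hydrolysed to the β,γ-saturated 6 with the C8'=C9' alkene left in place. The closest known reaction is ACDC reduction of β,β-dialkyl enals (citral → citronellal); the new feature is a β-methyl-β-alkenyl 2,4-dienal, requiring 1,4- over 1,6-selectivity, and the catalyst must discriminate methyl from an E-alkenyl group. The stereocentre is set by the same facial sense as Step 1, giving 7'R after reduction of the vinyl group.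

**Step 4**
Reactants: 6; 7 1-(triphenylphosphoranylidene)propan-2-one
Product: 8 (3E,6S,7E,10R)-6,10,14-trimethylpentadeca-3,7,13-trien-2-one
Conditions: 7 (1.3 equiv), toluene, 80 °C, 12 h
Reagents that add atoms: 7 (supplies –CH=CH–CO–CH3; SMILES CC(=O)C=P(c1ccccc1)(c1ccccc1)c1ccccc1)
Why: Wittig reaction of a stabilised ylide with an aliphatic aldehyde gives the E-enone; the β- and δ-stereocentres are not epimerisable under these weakly basic conditions.

**Step 5**
Reactants: 8; H2
Product: 9 (6R,10R)-6,10,14-trimethylpentadecan-2-one (hexahydrofarnesylacetone)
Conditions: H2 (10 bar), 5 % Pd/C, EtOAc, rt, 6 h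
Reagents that add atoms: none (only H)
Why: Catalytic hydrogenation saturates the enone C=C and both remaining alkenes; the high H2 pressure suppresses alkene migration, so C7' and C11' are untouched and become the (6R,10R) centres, matching the target chain.

**Step 6**
Reactants: 9; 10 vinylmagnesium bromide
Product: 11 isophytol, (3RS,7R,11R)-3,7,11,15-tetramethylhexadec-1-en-3-ol
Conditions: 10 (1.5 equiv), THF, 0 °C → rt, 2 h; aq. NH4Cl workup
Reagents that add atoms: 10 (vinyl group; SMILES C=C[Mg]Br)
Why: Grignard 1,2-addition to a methyl ketone; the new tertiary carbinol stereocentre is irrelevant because it is destroyed on ionisation in Step 7.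

**Step 7**
Reactants: 11; 12 menadiol (2-methylnaphthalene-1,4-diol)
Product: 13 phylloquinol, 2-methyl-3-[(2E,7R,11R)-phytyl]naphthalene-1,4-diol
Conditions: BF3·OEt2 (10 mol %), dioxane, 45 °C, N2, 3 h
Reagents that add atoms: none beyond the numbered reactants (BF3 is a catalyst)
Why: Lewis-acid ionisation of the tertiary allylic alcohol gives the phytyl/isophytyl cation, which alkylates the free C3 position of the electron-rich hydroquinone at its primary terminus (Friedel–Crafts allylation), forming the E-trisubstituted alkene (expected E:Z about 9:1).

**Step 8**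
Reactants: 13; Ag2O
Product: 14 phylloquinone (vitamin K1), the target
Conditions: Ag2O (2.5 equiv), Et2O, rt, 1 h, dark; then AgNO3-silica chromatography to remove the 2'Z isomer
Reagents that add atoms: none (Ag2O only removes 2 H)
Why: Mild two-electron oxidation of the hydroquinone to the quinone leaves the alkene and all stereocentres intact.

## Compound list
1 | citral, (2E/Z)-3,7-dimethylocta-2,6-dienal | O=C/C=C(\C)CCC=C(C)C | starting material
2 | Hantzsch ester | CCOC(=O)C1=C(C)NC(C)=C(C(=O)OCC)C1 | starting material (hydride source)
3 | (R)-citronellal | O=CC[C@H](C)CCC=C(C)C | intermediate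
4 | (E)-(3-formylbut-2-en-1-yl)triphenylphosphonium chloride | O=C/C=C(\C)C[P+](c1ccccc1)(c1ccccc1)c1ccccc1.[Cl-] | starting material
5 | (2E,4E,7R)-3,7,11-trimethyldodeca-2,4,10-trienal | O=C/C=C(\C)/C=C/C[C@H](C)CCC=C(C)C | intermediate
6 | (3S,4E,7R)-3,7,11-trimethyldodeca-4,10-dienal | O=CC[C@H](C)/C=C/C[C@H](C)CCC=C(C)C | intermediate
7 | 1-(triphenylphosphoranylidene)propan-2-one | CC(=O)C=P(c1ccccc1)(c1ccccc1)c1ccccc1 | starting material
8 | (3E,6S,7E,10R)-6,10,14-trimethylpentadeca-3,7,13-trien-2-one | CC(=O)/C=C/C[C@H](C)/C=C/C[C@H](C)CCC=C(C)C | intermediate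
9 | (6R,10R)-6,10,14-trimethylpentadecan-2-one | CC(=O)CCC[C@H](C)CCC[C@H](C)CCCC(C)C | intermediate
10 | vinylmagnesium bromide | C=C[Mg]Br | starting material
11 | (7R,11R)-isophytol (C3 epimeric mixture) | C=CC(C)(O)CCC[C@H](C)CCC[C@H](C)CCCC(C)C | intermediate
12 | menadiol | Cc1cc(O)c2ccccc2c1O | starting material
13 | phylloquinol | Cc1c(C/C=C(\C)CCC[C@H](C)CCC[C@H](C)CCCC(C)C)c(O)c2ccccc2c1O | intermediate
14 | phylloquinone (vitamin K1) | CC1=C(C/C=C(\C)CCC[C@H](C)CCC[C@H](C)CCCC(C)C)C(=O)c2ccccc2C1=O | target

**Total step count:** 8. **Longest linear sequence:** 8 steps, from citral to 14.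

## Three steps most likely to fail
1. **Step 3 (proposed new dienal reduction).** Risks are 1,6-reduction, low ee, or sensitivity to E/Z geometry.
   - Fallback, using known chemistry only: hydrogenate 3 after Wittig with 7 to the methyl ketone (6R)-6,10-dimethylundecan-2-one. Then do HWE with diethyl (2-(tert-butylimino)ethyl)phosphonate and hydrolysis to the β,β-dialkyl enal (E)-3,7,11-trimethyldodec-2-enal. Reduce it under the Step 1 citral-type ACDC conditions, with whichever TRIP enantiomer delivers (3R,7R)-3,7,11-trimethyldodecanal, then use 7 and hydrogenation to reach 9. This adds 3 steps.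
2. **Step 7 (Friedel–Crafts allylation).** Risks are E/Z erosion, O-alkylation and low yield.
   - Fallback: convert 9 by HWE with triethyl phosphonoacetate, separate the E-ester, and reduce with DIBAL-H to (7R,11R)-phytol. Couple that primary E-allylic alcohol with 12 under BF3 catalysis, then oxidise with Ag2O.
3. **Step 5 (global hydrogenation).** Pd-mediated alkene migration at the allylic C7' centre would destroy it.
   - Fallback: reduce the conjugated and disubstituted alkenes with diimide (from 2-nitrobenzenesulfonylhydrazide/Et3N), which cannot migrate alkenes. Then hydrogenate only the remote isopropylidene alkene over Pd/C.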